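## The problem

The target is a trans-2,3-diaryl-2,3-dihydrobenzofuran that carries three arene units on a small bicyclic core: a catechol ring on C2, a resorcinol ring on C3 and, on the fused benzene ring (ring B), a hydroxyl at C6 and an (E)-3,5-dihydroxystyryl group at C5. There are two stereocentres, C2 (S) and C3 (S), adjacent and trans. The trans relation is the thermodynamically preferred one, so either centre can steer the other, but the absolute configuration has to come from a reagent or catalyst. Seven free phenols, two of them a catechol that oxidises easily, rule out basic aerobic conditions at the end. The benzylic C2–O1 bond is para to an oxygen of its aryl group and ionises under acid, C3–H is doubly benzylic, and the C5 styrene is a 2,4-dioxygenated stilbene that polymerises with acid and isomerises in light. The phenols therefore have to be freed without acid once the stilbene exists, and the stilbene should be made late. The feature that invites a cycloaddition is the oxygen pattern of ring B: O1 on C7a and the oxygen on C6 are 1,3-related with the unsubstituted C7 between them, so C7a=C7–C6=C5 is a 1-alkoxy-3-oxybutadiene whose alkoxy oxygen is O1 itself. The two remaining ring carbons, C3a and the unsubstituted C4, are then an alkyne attached to C3, with O1–C2–C3 as the tether. C5 is ortho to the C6 hydroxyl and para to O1, so its carbon substituent can be added after the ring exists.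

## Retrosynthesis

**Unmasking (22 from 21).** Five O–Si bonds are cut last. Silyl ethers are preferred to methyl ethers at this stage because buffered fluoride frees the phenols without acid or base; exhaustive boron halide cleavage of methyl ethers in the presence of the 2,4-dioxygenated stilbene is judged the weaker neighbour. 21 differs from 22 only by the silyl groups, and the forward step only has to be mild.

**Stilbene (21 from 19 and 20).** The bond between the styryl carbon and the resorcinol ring is cut, which points to a Mizoroki–Heck arylation of vinylarene 19 with 5-iodobenzene-1,3-diol 20. The neighbouring cut through the C=C bond (olefination of aldehyde 18) would need a benzylic phosphorus reagent with fluoride-labile protection, itself several steps long, whereas 20 is used unprotected. One arene unit is removed; the forward reaction must arylate the terminal alkene carbon and give the E alkene.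

**Vinyl group and change of protecting groups (19 from 18, 18 from 17, 17 from 16).** The C=CH2 bond goes back to aldehyde 18, the five silyl ethers to pentaphenol 17, and the four phenols of the pendant rings to the methyl ethers of 16. The methyl ethers are cleaved at the aldehyde stage, before any alkene is present, where the formyl group para to O1 makes that oxygen a poor donor. The forward steps ask that the dihydrofuran survive BBr3.

**C5 carbon (16 from 14, 14 from 13).** The C5–CHO bond is cut. The magnesium phenoxide of 14 delivers formaldehyde to an ortho position, and C5 (para to O1, unhindered) should be preferred to C7, which lies between two oxygens. Electrophilic halogenation or Vilsmeier formylation would attack the dimethoxyphenyl rings instead. Phenol 14 comes from silyl ether 13 by fluoride.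

**Ring B (13 from 12, 12 from 11).** Two hydrogens are added back and then C3a–C7a and C4–C5 are cut. This opens both rings of the bicycle at once and leads to the acyclic dienyne 11, which already holds C2, C3, both aryl groups and all ring B carbons. Closing ring B onto a preformed arene would instead need a halogen or directing group on that arene. The forward reaction must be an intramolecular [4+2] of an electron-rich diene with an unactivated alkyne, followed by a dehydrogenation that spares C2–H and C3–H.

**Diene (11 from 10, 10 from 8 and 9).** The enol O–Si bond and then the O1–C7a bond are cut. This reduces the diene to the commercial ynone 9 and the homopropargylic alcohol 8; the oxygen of 8 becomes O1. The forward steps are an oxa-Michael addition that must give the E enol ether and a soft enolisation.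

**Stereodiad (8 from 5 and 6).** The C2–C3 bond (C1–C2 of the butynol) is cut between two fragments of similar size, each derived from a commercial benzaldehyde. An allenylzinc addition is chosen because it forms this bond, places the alkyne and sets both stereocentres in one step. An epoxide opening by an alkynyl nucleophile would attack the wrong benzylic carbon. The forward reaction must transfer the configuration of mesylate 5 to C3 and give the anti carbinol.

**Propargylic alcohol (5 from 4, 4 from 3, 3 from 1 and 2).** The O–S bond, then the resolution, then the C–C bond between the carbinol carbon and the alkyne are undone. A lipase resolution is preferred to asymmetric reduction of the aryl ethynyl ketone, in which aryl and alkynyl groups are poorly distinguished.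

## Roads not taken

**Alternative 1:** Flavanone ring contraction. The cut is C3–C3a. Flavanone A2 would be treated with PhI(OAc)2 and H2SO4 in trimethyl orthoformate; the trivalent iodine reagent attacks the enol ether at the flavanone C3, the fused arene migrates from the ketal carbon to that carbon, and the pyranone contracts to the dihydrofuran ester A1.
- Merits: the contraction is established on exactly this ring system and gives the trans product. The C5 bromine is in place from the start, so the styryl group needs one Heck reaction and no regioselective formylation. In that respect it is better than the chosen plan.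
- Weak points: A1 carries an ester, not the resorcinol ring, at C3. The ester would have to be exchanged for an aryl group by a decarboxylative arylation next to the labile C2–O1 bond, which costs about three steps. The flavanone can racemise through its chalcone under the acidic conditions, and the veratryl ring is exposed to an electrophilic oxidant. The C6 methyl ether would later need a Lewis acid.
- Against it the chosen plan sets: both aryl groups and both stereocentres are in place before ring B is made, and the ring-forming conditions are neutral.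

**Alternative 2:** Pyrone Diels–Alder with loss of CO2. The cuts are C7a–C7 and C3a–C4. The silyl ketene acetal of lactone A4 would add across C3 and C6 of pyrone A5; loss of CO2 and then of silanol gives benzoate A3.
- Merits: it is convergent, ring B arrives aromatic without an oxidant, and the C5 carbon and C6 oxygen are already there. Here it is clearly better than the chosen plan, which needs a dehydrogenation and a later formylation.
- Weak points: the reaction is intermolecular and the dienophile carbon C3a is hindered by the C3 aryl group. Enantiopure trans-A4 needs its own asymmetric synthesis. The aromatising elimination at the orthoester-like C7a can expel O1 instead of silanol, which opens the dihydrofuran. The C6 methyl ether again forces a late Lewis acid demethylation.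
- Against it the chosen plan sets: regiochemistry by tether, aromatisation by loss of hydrogen (so O1 cannot leave), and a C6 silyl ether that is removed with fluoride.

**Alternative 3:** Aryne insertion into a stilbene oxide. The cuts are O1–C7a and C3–C3a. Fluoride would release the aryne from silyl triflate A8; the oxygen of epoxide A7 adds to C7a, the C3–O bond breaks, and the aryl anion at C3a captures C3 to give A6.
- Merits: it is the most convergent road. Both ring bonds form in one step from an epoxide that asymmetric epoxidation can supply, so the core is reached in fewer steps than in the chosen plan.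
- Weak points: C3 passes through an ionised benzylic centre, so the trans relation and the enantiomeric purity are not assured. The chlorine serves only to direct the aryne and the mesylates only to tame the catechol ring; all three must be removed later, the mesylates with hydroxide. C5 is still unfunctionalised and C6 is a methyl ether.
- Against it the chosen plan sets: no dummy substituents, and stereocentres that are fixed in an acyclic step and never ionised afterwards.

Key step: step 7

Assumption: the configuration at C7a of cycloadduct 12 is left open, because both epimers aromatise to 13; compounds 2, 9 and 20 are taken as purchased.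

## Route

Step 1
Reactants: 1 3,5-dimethoxybenzaldehyde; 2 ethynylmagnesium bromide
Product: 3 1-(3,5-dimethoxyphenyl)prop-2-yn-1-ol (racemic)
Conditions: 2 (1.3 equiv, 0.5 M in THF), THF, 0 °C to rt; aq. NH4Cl
Reagents that add atoms: none
Why: 1,2-Addition of an alkynyl Grignard reagent to a non-enolisable aryl aldehyde; no stereocontrol is sought here.

Step 2
Reactants: 3 1-(3,5-dimethoxyphenyl)prop-2-yn-1-ol (racemic)
Product: 4 (1S)-1-(3,5-dimethoxyphenyl)prop-2-yn-1-ol
Conditions: immobilised Candida antarctica lipase B, vinyl acetate (3 equiv), MTBE, 30 °C, to just beyond half conversion; chromatography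
Reagents that add atoms: none
Why: Lipase-catalysed kinetic resolution by enantioselective transesterification; with aryl as the large and ethynyl as the small substituent the enzyme should acetylate the (R)-alcohol and leave the (S)-alcohol 4, whose enantiomeric purity rises once conversion passes one half.

Step 3
Reactants: 4 (1S)-1-(3,5-dimethoxyphenyl)prop-2-yn-1-ol
Product: 5 (1S)-1-(3,5-dimethoxyphenyl)prop-2-yn-1-yl methanesulfonate
Conditions: MsCl (1.2 equiv), Et3N (1.5 equiv), CH2Cl2, −78 °C; cold aq. NaHCO3 wash, used at once without chromatography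
Reagents that add atoms: methanesulfonyl chloride, CS(=O)(=O)Cl
Why: O-Sulfonylation leaves the C–O bond untouched, so the configuration is retained; the two meta methoxy groups do not stabilise a benzylic cation, which should keep this secondary propargylic mesylate intact in the cold.

Step 4
Reactants: 5 (1S)-1-(3,5-dimethoxyphenyl)prop-2-yn-1-yl methanesulfonate; 6 3,4-dimethoxybenzaldehyde
Product: 8 (1S,2R)-1-(3,4-dimethoxyphenyl)-2-(3,5-dimethoxyphenyl)but-3-yn-1-ol, via allenyl(ethyl)zinc 7 (not isolated)
Conditions: 6 (1.0 equiv), 5 (1.3 equiv), Pd(OAc)2 (5 mol%), PPh3 (5 mol%), Et2Zn (3 equiv), THF, −78 to −20 °C; aq. NH4Cl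
Reagents that add atoms: none
Why: Palladium-catalysed umpolung propargylation: zerovalent palladium (from Pd(OAc)2 and Et2Zn) displaces the mesylate anti (SN2′), Et2Zn takes over the allenyl group with retention to give 7, and 7 adds to 6 through a closed six-membered SE2′ transition state. The new bond forms at the former carbinol carbon with overall inversion, which sets C2 as R, and the aldehyde aryl group lies away from the allenyl aryl group in that transition state, which sets the anti (1S) carbinol.

Step 5
Reactants: 8 (1S,2R)-1-(3,4-dimethoxyphenyl)-2-(3,5-dimethoxyphenyl)but-3-yn-1-ol; 9 but-3-yn-2-one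
Product: 10 (3E)-4-{[(1S,2R)-1-(3,4-dimethoxyphenyl)-2-(3,5-dimethoxyphenyl)but-3-yn-1-yl]oxy}but-3-en-2-one
Conditions: 9 (1.5 equiv), PMe3 (10 mol%), CH2Cl2, 0 °C to rt
Reagents that add atoms: none
Why: Phosphine-catalysed oxa-Michael addition of an alcohol to an ynone, which gives the (E)-β-alkoxy enone; the catalytic ion pair is not basic enough to isomerise the propargylic position, and neither stereocentre is touched.

Step 6
Reactants: 10 (3E)-4-{[(1S,2R)-1-(3,4-dimethoxyphenyl)-2-(3,5-dimethoxyphenyl)but-3-yn-1-yl]oxy}but-3-en-2-one
Product: 11 tert-butyl({(3E)-4-{[(1S,2R)-1-(3,4-dimethoxyphenyl)-2-(3,5-dimethoxyphenyl)but-3-yn-1-yl]oxy}buta-1,3-dien-2-yl}oxy)dimethylsilane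
Conditions: TBSOTf (1.3 equiv), Et3N (2.5 equiv), Et2O, −78 to 0 °C; filtration through Et3N-deactivated silica
Reagents that add atoms: tert-butyldimethylsilyl trifluoromethanesulfonate, CC(C)(C)[Si](C)(C)OS(=O)(=O)C(F)(F)F
Why: Soft enolisation and O-silylation of the methyl ketone of a vinylogous ester, the usual entry to 1-alkoxy-3-silyloxybutadienes; the (E)-enol ether double bond is not touched.

Step 7
Reactants: 11 tert-butyl({(3E)-4-{[(1S,2R)-1-(3,4-dimethoxyphenyl)-2-(3,5-dimethoxyphenyl)but-3-yn-1-yl]oxy}buta-1,3-dien-2-yl}oxy)dimethylsilane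
Product: 13 tert-butyl{[(2S,3S)-2-(3,4-dimethoxyphenyl)-3-(3,5-dimethoxyphenyl)-2,3-dihydro-1-benzofuran-6-yl]oxy}dimethylsilane, via cyclohexadiene cycloadduct 12 (not isolated)
Conditions: degassed PhMe (0.01 M), silanised sealed tube, 170 °C; cool to 0 °C, DDQ (1.0 equiv)
Reagents that add atoms: none
Why: Type 1 intramolecular Diels–Alder reaction followed by dehydrogenation: the s-cis 1-alkoxy-3-silyloxydiene (C7a=C7–C6=C5) adds across the tethered terminal alkyne (C3a≡C4) in a concerted, asynchronous [4+2] that forms C3a–C7a and C4–C5 and gives the 1,4-cyclohexadiene 12; the closest known reaction type is the thermal cycloaddition of 1,3-dien-8-ynes followed by DDQ aromatisation. The dihydrofuran ring is closed as the tether ring, by the C3a–C7a bond across the three-atom link O1–C2–C3, and ring B is closed by the [4+2] itself. The only new stereocentre, C7a, is set by the diene face that the trans-diaryl tether presents, but it is erased on aromatisation, and C2 and C3 take no part and have no ionisable or acidic neighbour under neutral thermal conditions. DDQ then removes hydride from C7a, which is doubly allylic and attached to O1, to give a cation stabilised by O1 and the C6 silyloxy group, and loss of the C5 proton gives arene 13; loss of the silyl group instead would give phenol 14, the product of the next step. Regiochemistry is secured by the short tether and the (E)-enol ether, which allow only the fused mode (C7a to C3a, C5 to C4), and chemoselectivity by using one equivalent of DDQ at 0 °C, since the cyclohexadiene is a far better hydride donor than C2–H or C3–H. The electron-rich diene and the unactivated alkyne are poorly matched electronically, which is offset by intramolecularity and by the two aryl groups on the tether, which favour the reactive rotamer. The oxidant is added to the same flask without aqueous work-up, because hydrolysis of the silyl enol ether in 12 would allow β-elimination of O1.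

Step 8
Reactants: 13 tert-butyl{[(2S,3S)-2-(3,4-dimethoxyphenyl)-3-(3,5-dimethoxyphenyl)-2,3-dihydro-1-benzofuran-6-yl]oxy}dimethylsilane
Product: 14 (2S,3S)-2-(3,4-dimethoxyphenyl)-3-(3,5-dimethoxyphenyl)-2,3-dihydro-1-benzofuran-6-ol
Conditions: TBAF (1.1 equiv), AcOH (1.1 equiv), THF, 0 °C
Reagents that add atoms: none
Why: Fluoride cleavage of an aryl silyl ether; the acetic acid buffer keeps the phenoxide concentration low and the methyl ethers are inert.

Step 9
Reactants: 14 (2S,3S)-2-(3,4-dimethoxyphenyl)-3-(3,5-dimethoxyphenyl)-2,3-dihydro-1-benzofuran-6-ol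
Product: 16 (2S,3S)-2-(3,4-dimethoxyphenyl)-3-(3,5-dimethoxyphenyl)-6-hydroxy-2,3-dihydro-1-benzofuran-5-carbaldehyde, via 5-hydroxymethyl phenol 15 (not isolated)
Conditions: MgCl2 (2 equiv), Et3N (4 equiv), (CH2O)n (6 equiv), MeCN, reflux; 1 M HCl work-up
Reagents that add atoms: formaldehyde (as paraformaldehyde), C=O
Why: Casnati–Skattebøl ortho-formylation: the magnesium phenoxide delivers formaldehyde to the ortho carbon through a chelate to give 15, whose alkoxide transfers hydride to a second formaldehyde. C5 (para to O1, unhindered) should be preferred to C7 between the two oxygens, and the dimethoxyphenyl rings, which have no phenol, are not attacked.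

Step 10
Reactants: 16 (2S,3S)-2-(3,4-dimethoxyphenyl)-3-(3,5-dimethoxyphenyl)-6-hydroxy-2,3-dihydro-1-benzofuran-5-carbaldehyde
Product: 17 (2S,3S)-2-(3,4-dihydroxyphenyl)-3-(3,5-dihydroxyphenyl)-6-hydroxy-2,3-dihydro-1-benzofuran-5-carbaldehyde
Conditions: BBr3 (10 equiv, 1 M in CH2Cl2), CH2Cl2, −78 to 0 °C; ice-water quench
Reagents that add atoms: none
Why: Lewis acid cleavage of aryl methyl ethers (bromide attacks the methyl group of the borane–ether adduct), a reaction of a kind known for methoxylated trans-2,3-diaryl-2,3-dihydrobenzofurans. No alkene is present yet; the formyl group para to O1 and the boron-bound catechol oxygens make ionisation of C2–O1 unfavourable, and any ring opening that did occur should reclose to the trans isomer on work-up because C3 is untouched.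

Step 11
Reactants: 17 (2S,3S)-2-(3,4-dihydroxyphenyl)-3-(3,5-dihydroxyphenyl)-6-hydroxy-2,3-dihydro-1-benzofuran-5-carbaldehyde
Product: 18 (2S,3S)-2-[3,4-bis(tert-butyldimethylsilyloxy)phenyl]-3-[3,5-bis(tert-butyldimethylsilyloxy)phenyl]-6-(tert-butyldimethylsilyloxy)-2,3-dihydro-1-benzofuran-5-carbaldehyde
Conditions: TBSCl (7.5 equiv), imidazole (15 equiv), DMF, rt
Reagents that add atoms: tert-butyldimethylsilyl chloride, CC(C)(C)[Si](C)(C)Cl
Why: Imidazole-promoted silylation of all five phenols; it gives a lipophilic, non-acidic substrate for the ylide and the palladium step.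

Step 12
Reactants: 18 (2S,3S)-2-[3,4-bis(tert-butyldimethylsilyloxy)phenyl]-3-[3,5-bis(tert-butyldimethylsilyloxy)phenyl]-6-(tert-butyldimethylsilyloxy)-2,3-dihydro-1-benzofuran-5-carbaldehyde
Product: 19 (2S,3S)-2-[3,4-bis(tert-butyldimethylsilyloxy)phenyl]-3-[3,5-bis(tert-butyldimethylsilyloxy)phenyl]-6-(tert-butyldimethylsilyloxy)-5-ethenyl-2,3-dihydro-1-benzofuran
Conditions: Ph3PCH3Br (1.5 equiv), KN(SiMe3)2 (1.4 equiv), THF, −78 to 0 °C
Reagents that add atoms: methyltriphenylphosphonium bromide, C[P+](c1ccccc1)(c1ccccc1)c1ccccc1.[Br-]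
Why: Wittig methylenation of an aryl aldehyde; the non-stabilised ylide does not attack aryl silyl ethers and there is no acidic centre next to the aldehyde.

Step 13
Reactants: 19 (2S,3S)-2-[3,4-bis(tert-butyldimethylsilyloxy)phenyl]-3-[3,5-bis(tert-butyldimethylsilyloxy)phenyl]-6-(tert-butyldimethylsilyloxy)-5-ethenyl-2,3-dihydro-1-benzofuran; 20 5-iodobenzene-1,3-diol
Product: 21 5-[(E)-2-{(2S,3S)-2-[3,4-bis(tert-butyldimethylsilyloxy)phenyl]-3-[3,5-bis(tert-butyldimethylsilyloxy)phenyl]-6-(tert-butyldimethylsilyloxy)-2,3-dihydro-1-benzofuran-5-yl}ethenyl]benzene-1,3-diol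
Conditions: 20 (1.3 equiv), Pd(OAc)2 (5 mol%), P(o-tol)3 (15 mol%), Et3N (3 equiv), MeCN, 80 °C, dark
Reagents that add atoms: none
Why: Mizoroki–Heck arylation of a styrene: syn carbopalladation at the terminal carbon and syn β-hydride elimination give the (E)-stilbene. Free phenols are tolerated with an amine base, and any silyl transfer between phenols is harmless because all silyl groups are removed next.

Step 14
Reactants: 21 5-[(E)-2-{(2S,3S)-2-[3,4-bis(tert-butyldimethylsilyloxy)phenyl]-3-[3,5-bis(tert-butyldimethylsilyloxy)phenyl]-6-(tert-butyldimethylsilyloxy)-2,3-dihydro-1-benzofuran-5-yl}ethenyl]benzene-1,3-diol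
Product: 22 5-[(E)-2-[(2S,3S)-2-(3,4-dihydroxyphenyl)-3-(3,5-dihydroxyphenyl)-6-hydroxy-2,3-dihydro-1-benzofuran-5-yl]ethenyl]benzene-1,3-diol
Conditions: TBAF (6 equiv), AcOH (6 equiv), THF, 0 °C, argon, dark; reversed-phase chromatography
Reagents that add atoms: none
Why: Fluoride cleavage of aryl silyl ethers under acetic acid buffering, which exposes neither the stilbene and C2–O1 to acid nor the catechol to free phenoxide in air.

## Compound list

1 | 3,5-dimethoxybenzaldehyde | COc1cc(C=O)cc(OC)c1 | starting material
2 | ethynylmagnesium bromide | C#C[Mg]Br | starting material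
3 | 1-(3,5-dimethoxyphenyl)prop-2-yn-1-ol (racemic) | C#CC(O)c1cc(OC)cc(OC)c1 | intermediate
4 | (1S)-1-(3,5-dimethoxyphenyl)prop-2-yn-1-ol | C#C[C@H](O)c1cc(OC)cc(OC)c1 | intermediate
5 | (1S)-1-(3,5-dimethoxyphenyl)prop-2-yn-1-yl methanesulfonate | C#C[C@H](OS(C)(=O)=O)c1cc(OC)cc(OC)c1 | intermediate
6 | 3,4-dimethoxybenzaldehyde | COc1ccc(C=O)cc1OC | starting material
7 | (aS)-[3-(3,5-dimethoxyphenyl)propa-1,2-dien-1-yl](ethyl)zinc | CC[Zn]C([H])=[C@@]=C([H])c1cc(OC)cc(OC)c1 | intermediate (not isolated)
8 | (1S,2R)-1-(3,4-dimethoxyphenyl)-2-(3,5-dimethoxyphenyl)but-3-yn-1-ol | O[C@H](c1ccc(OC)c(OC)c1)[C@H](C#C)c1cc(OC)cc(OC)c1 | intermediate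
9 | but-3-yn-2-one | CC(=O)C#C | starting material
10 | (3E)-4-{[(1S,2R)-1-(3,4-dimethoxyphenyl)-2-(3,5-dimethoxyphenyl)but-3-yn-1-yl]oxy}but-3-en-2-one | CC(=O)/C=C/O[C@H](c1ccc(OC)c(OC)c1)[C@H](C#C)c1cc(OC)cc(OC)c1 | intermediate
11 | tert-butyl({(3E)-4-{[(1S,2R)-1-(3,4-dimethoxyphenyl)-2-(3,5-dimethoxyphenyl)but-3-yn-1-yl]oxy}buta-1,3-dien-2-yl}oxy)dimethylsilane | C=C(O[Si](C)(C)C(C)(C)C)/C=C/O[C@H](c1ccc(OC)c(OC)c1)[C@H](C#C)c1cc(OC)cc(OC)c1 | intermediate
12 | tert-butyl{[(2S,3S)-2-(3,4-dimethoxyphenyl)-3-(3,5-dimethoxyphenyl)-2,3,5,7a-tetrahydro-1-benzofuran-6-yl]oxy}dimethylsilane (C7a either way) | CC(C)(C)[Si](C)(C)OC1CC=C2C(C=1)O[C@H](c1ccc(OC)c(OC)c1)[C@H]2c1cc(OC)cc(OC)c1 | intermediate (not isolated)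
13 | tert-butyl{[(2S,3S)-2-(3,4-dimethoxyphenyl)-3-(3,5-dimethoxyphenyl)-2,3-dihydro-1-benzofuran-6-yl]oxy}dimethylsilane | CC(C)(C)[Si](C)(C)Oc1ccc2c(c1)O[C@H](c1ccc(OC)c(OC)c1)[C@H]2c1cc(OC)cc(OC)c1 | intermediate
14 | (2S,3S)-2-(3,4-dimethoxyphenyl)-3-(3,5-dimethoxyphenyl)-2,3-dihydro-1-benzofuran-6-ol | Oc1ccc2c(c1)O[C@H](c1ccc(OC)c(OC)c1)[C@H]2c1cc(OC)cc(OC)c1 | intermediate
15 | (2S,3S)-2-(3,4-dimethoxyphenyl)-3-(3,5-dimethoxyphenyl)-5-(hydroxymethyl)-2,3-dihydro-1-benzofuran-6-ol (present as its magnesium salt) | OCc1cc2c(cc1O)O[C@H](c1ccc(OC)c(OC)c1)[C@H]2c1cc(OC)cc(OC)c1 | intermediate (not isolated)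
16 | (2S,3S)-2-(3,4-dimethoxyphenyl)-3-(3,5-dimethoxyphenyl)-6-hydroxy-2,3-dihydro-1-benzofuran-5-carbaldehyde | O=Cc1cc2c(cc1O)O[C@H](c1ccc(OC)c(OC)c1)[C@H]2c1cc(OC)cc(OC)c1 | intermediate
17 | (2S,3S)-2-(3,4-dihydroxyphenyl)-3-(3,5-dihydroxyphenyl)-6-hydroxy-2,3-dihydro-1-benzofuran-5-carbaldehyde | O=Cc1cc2c(cc1O)O[C@H](c1ccc(O)c(O)c1)[C@H]2c1cc(O)cc(O)c1 | intermediate
18 | (2S,3S)-2-[3,4-bis(tert-butyldimethylsilyloxy)phenyl]-3-[3,5-bis(tert-butyldimethylsilyloxy)phenyl]-6-(tert-butyldimethylsilyloxy)-2,3-dihydro-1-benzofuran-5-carbaldehyde | O=Cc1cc2c(cc1O[Si](C)(C)C(C)(C)C)O[C@H](c1ccc(O[Si](C)(C)C(C)(C)C)c(O[Si](C)(C)C(C)(C)C)c1)[C@H]2c1cc(O[Si](C)(C)C(C)(C)C)cc(O[Si](C)(C)C(C)(C)C)c1 | intermediate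
19 | (2S,3S)-2-[3,4-bis(tert-butyldimethylsilyloxy)phenyl]-3-[3,5-bis(tert-butyldimethylsilyloxy)phenyl]-6-(tert-butyldimethylsilyloxy)-5-ethenyl-2,3-dihydro-1-benzofuran | C=Cc1cc2c(cc1O[Si](C)(C)C(C)(C)C)O[C@H](c1ccc(O[Si](C)(C)C(C)(C)C)c(O[Si](C)(C)C(C)(C)C)c1)[C@H]2c1cc(O[Si](C)(C)C(C)(C)C)cc(O[Si](C)(C)C(C)(C)C)c1 | intermediate
20 | 5-iodobenzene-1,3-diol | Oc1cc(O)cc(I)c1 | starting material
21 | 5-[(E)-2-{(2S,3S)-2-[3,4-bis(tert-butyldimethylsilyloxy)phenyl]-3-[3,5-bis(tert-butyldimethylsilyloxy)phenyl]-6-(tert-butyldimethylsilyloxy)-2,3-dihydro-1-benzofuran-5-yl}ethenyl]benzene-1,3-diol | Oc1cc(O)cc(/C=C/c2cc3c(cc2O[Si](C)(C)C(C)(C)C)O[C@H](c2ccc(O[Si](C)(C)C(C)(C)C)c(O[Si](C)(C)C(C)(C)C)c2)[C@H]3c2cc(O[Si](C)(C)C(C)(C)C)cc(O[Si](C)(C)C(C)(C)C)c2)c1 | intermediate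
22 | 5-[(E)-2-[(2S,3S)-2-(3,4-dihydroxyphenyl)-3-(3,5-dihydroxyphenyl)-6-hydroxy-2,3-dihydro-1-benzofuran-5-yl]ethenyl]benzene-1,3-diol | Oc1cc(O)cc(/C=C/c2cc3c(cc2O)O[C@H](c2ccc(O)c(O)c2)[C@H]3c2cc(O)cc(O)c2)c1 | target

## Step count and least certain steps

Total: 14 steps. Longest linear sequence: 14 steps (1 to 22); compounds 2, 6, 9 and 20 enter as purchased.

**Step 7 (key step).**
- What may go wrong: the cycloaddition of an electron-rich diene with an unactivated alkyne may be slower than thermal desilylation or polymerisation of the silyl dienol ether. Hydrolysis of the silyl enol ether in the cycloadduct followed by β-elimination of O1 would aromatise with opening of the dihydrofuran. Over-oxidation at C2–H or C3–H by DDQ is a lesser risk.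
- Fallback: the pericyclic reaction is replaced by a metal-templated cycloaddition that does not depend on frontier-orbital matching. It sets out from 11, which is treated with [RhCl(C8H14)2]2 and P[OCH(CF3)2]3 in THF at 25–55 °C; monovalent rhodium couples diene and alkyne through a metallacycle and reductive elimination gives the same cyclohexadiene 12. DDQ is then added as before and the route is rejoined at 13. No new compound arises (F0).

**Step 4.**
- What may go wrong: ionisation of the benzylic propargylic mesylate before it meets the catalyst; racemisation of the aryl-substituted allenylpalladium or allenylzinc species, which erodes the enantiomeric purity; weaker anti preference with an aromatic aldehyde.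
- Fallback: chirality transfer is given up for a diastereoselective racemic coupling and a classical resolution. It sets out from 3 and 6. Benzoylation of 3 (BzCl, pyridine) gives the storable 1-(3,5-dimethoxyphenyl)prop-2-yn-1-yl benzoate (racemic) F1. F1 with 6, Pd(PPh3)4 and Et2Zn in THF at rt gives racemic anti-1-(3,4-dimethoxyphenyl)-2-(3,5-dimethoxyphenyl)but-3-yn-1-ol F2. Esterification with (S)-2-methoxy-2-phenylacetic acid (DCC, DMAP) and separation of the diastereomers gives (1S,2R)-1-(3,4-dimethoxyphenyl)-2-(3,5-dimethoxyphenyl)but-3-yn-1-yl (2S)-2-methoxy-2-phenylacetate F3; its diastereomer, (1R,2S)-1-(3,4-dimethoxyphenyl)-2-(3,5-dimethoxyphenyl)but-3-yn-1-yl (2S)-2-methoxy-2-phenylacetate F4, is set aside. Methanolysis of F3 (K2CO3, MeOH) rejoins the route at 8.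

**Step 5.**
- What may go wrong: slow addition of the hindered secondary benzylic alcohol while the ynone oligomerises; isomerisation of the doubly activated propargylic C–H to the allene by the alkoxide ion pair.
- Fallback: nucleophile catalysis is replaced by an acid-catalysed alkoxy exchange. It sets out from 8, which is heated with commercial (E)-4-methoxybut-3-en-2-one and pyridinium p-toluenesulfonate in toluene over 5 Å molecular sieves that take up methanol, and comes back at 10. No new compound arises (F0).

**Step 13.**
- What may go wrong: slow oxidative addition into the electron-rich, unprotected iodoresorcinol; arylation at the internal carbon of the electron-rich ortho-silyloxystyrene; loss of silyl groups on prolonged heating.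
- Fallback: the stilbene is made by cross-coupling of an alkenylboron compound instead of by alkene arylation. It sets out from aldehyde 18. A boron–Wittig reaction with bis(pinacolato)borylmethane and lithium 2,2,6,6-tetramethylpiperidide in THF gives 2-[(E)-2-{(2S,3S)-2-[3,4-bis(tert-butyldimethylsilyloxy)phenyl]-3-[3,5-bis(tert-butyldimethylsilyloxy)phenyl]-6-(tert-butyldimethylsilyloxy)-2,3-dihydro-1-benzofuran-5-yl}ethenyl]-4,4,5,5-tetramethyl-1,3,2-dioxaborolane F5. Suzuki–Miyaura coupling of F5 with 20 (PdCl2(dppf), K3PO4, THF–H2O, 40 °C) comes back at 21.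

## Further compounds

F0 | step 7 | none | none
F1 | step 4 | 1-(3,5-dimethoxyphenyl)prop-2-yn-1-yl benzoate (racemic) | O=C(OC(C#C)c1cc(OC)cc(OC)c1)c1ccccc1
F2 | step 4 | anti-1-(3,4-dimethoxyphenyl)-2-(3,5-dimethoxyphenyl)but-3-yn-1-ol (racemate; one enantiomer drawn) | O[C@H](c1ccc(OC)c(OC)c1)[C@H](C#C)c1cc(OC)cc(OC)c1
F3 | step 4 | (1S,2R)-1-(3,4-dimethoxyphenyl)-2-(3,5-dimethoxyphenyl)but-3-yn-1-yl (2S)-2-methoxy-2-phenylacetate | CO[C@@H](c1ccccc1)C(=O)O[C@H](c1ccc(OC)c(OC)c1)[C@H](C#C)c1cc(OC)cc(OC)c1
F4 | step 4 | (1R,2S)-1-(3,4-dimethoxyphenyl)-2-(3,5-dimethoxyphenyl)but-3-yn-1-yl (2S)-2-methoxy-2-phenylacetate | CO[C@@H](c1ccccc1)C(=O)O[C@@H](c1ccc(OC)c(OC)c1)[C@@H](C#C)c1cc(OC)cc(OC)c1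
F0 | step 5 | none | none
F5 | step 13 | 2-[(E)-2-{(2S,3S)-2-[3,4-bis(tert-butyldimethylsilyloxy)phenyl]-3-[3,5-bis(tert-butyldimethylsilyloxy)phenyl]-6-(tert-butyldimethylsilyloxy)-2,3-dihydro-1-benzofuran-5-yl}ethenyl]-4,4,5,5-tetramethyl-1,3,2-dioxaborolane | CC1(C)OB(/C=C/c2cc3c(cc2O[Si](C)(C)C(C)(C)C)O[C@H](c2ccc(O[Si](C)(C)C(C)(C)C)c(O[Si](C)(C)C(C)(C)C)c2)[C@H]3c2cc(O[Si](C)(C)C(C)(C)C)cc(O[Si](C)(C)C(C)(C)C)c2)OC1(C)C
A1 | alternative 1 | methyl (2S,3S)-5-bromo-2-(3,4-dimethoxyphenyl)-6-methoxy-2,3-dihydro-1-benzofuran-3-carboxylate | Brc1cc2c(cc1OC)O[C@H](c1ccc(OC)c(OC)c1)[C@H]2C(=O)OC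
A2 | alternative 1 | (2S)-6-bromo-2-(3,4-dimethoxyphenyl)-7-methoxy-2,3-dihydro-4H-chromen-4-one | O=C1C[C@@H](c2ccc(OC)c(OC)c2)Oc2cc(OC)c(Br)cc21
A3 | alternative 2 | methyl (2S,3S)-2-(3,4-dimethoxyphenyl)-3-(3,5-dimethoxyphenyl)-6-methoxy-2,3-dihydro-1-benzofuran-5-carboxylate | COC(=O)c1cc2c(cc1OC)O[C@H](c1ccc(OC)c(OC)c1)[C@H]2c1cc(OC)cc(OC)c1
A4 | alternative 2 | (4R,5S)-5-(3,4-dimethoxyphenyl)-4-(3,5-dimethoxyphenyl)oxolan-2-one | O=C1C[C@H](c2cc(OC)cc(OC)c2)[C@@H](c2ccc(OC)c(OC)c2)O1
A5 | alternative 2 | methyl 4-methoxy-2-oxo-2H-pyran-5-carboxylate | COC(=O)C1=COC(=O)C=C1OC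
A6 | alternative 3 | (2S,3S)-4-chloro-2-[3,4-bis(methanesulfonyloxy)phenyl]-3-(3,5-dimethoxyphenyl)-6-methoxy-2,3-dihydro-1-benzofuran | COc1cc(Cl)c2c(c1)O[C@H](c1ccc(OS(C)(=O)=O)c(OS(C)(=O)=O)c1)[C@H]2c1cc(OC)cc(OC)c1
A7 | alternative 3 | (2R,3R)-2-[3,4-bis(methanesulfonyloxy)phenyl]-3-(3,5-dimethoxyphenyl)oxirane | O1[C@H](c2ccc(OS(C)(=O)=O)c(OS(C)(=O)=O)c2)[C@H]1c1cc(OC)cc(OC)c1
A8 | alternative 3 | 3-chloro-5-methoxy-2-(trimethylsilyl)phenyl trifluoromethanesulfonate | COc1cc(Cl)c([Si](C)(C)C)c(OS(=O)(=O)C(F)(F)F)c1
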